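**Remarks on the chemistry (assumptions)**
- Decalin carbons are numbered as in eremophilane: C3 ester carbon, C4 and C5 the methyl-bearing carbons, C8 ketone, C9 carbinol, C10 ring-fusion CH, C11–C13 side chain. α/β refer to the drawing in which the C5 methyl is β.
- 2,3-Dimethylcyclohex-2-en-1-one (1) is taken as purchasable; it is otherwise two standard steps from 2-methylcyclohexane-1,3-dione.
- The target is treated as the open γ-hydroxy-enone drawn; it may equilibrate with its cyclic hemiketal.

**Retrosynthetic overview**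
1. The C3 ester (Yamaguchi) and the C7 side chain (C-acetylation, Z-enol triflate, Stille hydroxymethylation) are disconnected, giving cis-decalinol 17 and trienoic acid 23.
2. Ring A of 17 is closed by intramolecular enolate alkylation (C1–C2); C4 and C3 are then fixed thermodynamically in the conformationally locked cis-decalin, and C9 by epoxidation of an enol ether.
3. Ring B, the quaternary C5, C10 and the C2–C3 bond come in one operation from cyclohexenone 8: MeLi adds to the ketone carbon (future C3) and the alkoxide undergoes an anionic oxy-Cope shift (C5–C10 formed, old ring bond C3–C8 broken).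
4. Enabling feature: in 8 the enone β-carbon, α-carbon and carbonyl carbon (future C5, C4, C3), the quaternary methoxy carbon (C8) and its E-alkenyl group (C9=C10) form a 3-oxy-1,5-diene. Its positions 1 and 4 are tied by the CH2–CH2 bridge (C6–C7) of a six-membered ring that is not in the target; this temporary ring forces a boat array, relays the one stereocentre (C8) to C5/C10 and becomes ring B.
5. Ring order: sacrificial cyclohexenone ring (bought) → ring B (step 6) → ring A (step 10). 8 comes from 1 by α′-oxygenation, asymmetric decarboxylative allylation and allylic C–H acetoxylation; 23 from (E)-oct-2-enal by alkyne homologation, carboalumination and Heck coupling.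

Key step: step 6

**Route**

Step 1
Reactants: 1 2,3-dimethylcyclohex-2-en-1-one
Product: 3 6-hydroxy-2,3-dimethylcyclohex-2-en-1-one (racemic), via lithium dienolate 2 (not isolated)
Conditions: LiN(i-Pr)2, THF, −78 °C; then 2-(phenylsulfonyl)-3-phenyloxaziridine, −78 °C; aq. NH4Cl
Reagents that add atoms: 2-(phenylsulfonyl)-3-phenyloxaziridine, O=S(=O)(c1ccccc1)N1OC1c1ccccc1
Why: kinetic α′-deprotonation of the enone and electrophilic enolate hydroxylation by an N-sulfonyloxaziridine; the new centre is racemic, which is harmless because it is planarised again in step 3.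

Step 2
Reactants: 3 6-hydroxy-2,3-dimethylcyclohex-2-en-1-one
Product: 4 6-methoxy-2,3-dimethylcyclohex-2-en-1-one (racemic)
Conditions: Ag2O, MeI, MeCN, 23 °C, dark
Reagents that add atoms: iodomethane, CI
Why: Williamson-type O-methylation under non-basic silver oxide conditions, which should avoid enolisation and α-ketol shift.

Step 3
Reactants: 4 6-methoxy-2,3-dimethylcyclohex-2-en-1-one
Product: 6 2-methoxy-5,6-dimethylcyclohexa-1,5-dien-1-yl prop-2-en-1-yl carbonate, via potassium dienolate 5 (not isolated)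
Conditions: KN(SiMe3)2, THF, −78 °C; allyl chloroformate, −78 → 0 °C
Reagents that add atoms: allyl chloroformate, C=CCOC(Cl)=O
Why: the only α-hydrogen (on the methoxy carbon) is removed kinetically and the potassium dienolate is O-acylated to the allyl enol carbonate, the standard substrate for decarboxylative allylation.

Step 4
Reactants: 6 2-methoxy-5,6-dimethylcyclohexa-1,5-dien-1-yl prop-2-en-1-yl carbonate
Product: 7 (6S)-6-methoxy-2,3-dimethyl-6-(prop-2-en-1-yl)cyclohex-2-en-1-one
Conditions: Pd2(dba)3 (2.5 mol%), (R)-4-tert-butyl-2-[2-(diphenylphosphino)phenyl]-4,5-dihydrooxazole ((R)-t-Bu-PHOX, 6.5 mol%), THF, 25 °C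
Reagents that add atoms: none
Why: palladium-catalysed decarboxylative asymmetric allylic alkylation of an α-alkoxy enol carbonate; the quaternary centre is set by the chiral P,N ligand, and the (R)-ligand is expected to give (S) by analogy with 2-alkyl substrates, the antipodal ligand being used if the sense proves opposite.

Step 5
Reactants: 7 (6S)-6-methoxy-2,3-dimethyl-6-(prop-2-en-1-yl)cyclohex-2-en-1-one
Product: 8 (2E)-3-[(1S)-1-methoxy-3,4-dimethyl-2-oxocyclohex-3-en-1-yl]prop-2-en-1-yl acetate
Conditions: Pd(OAc)2 (10 mol%), 1,4-benzoquinone (2 equiv), AcOH/DMSO (1:1), 40 °C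
Reagents that add atoms: acetic acid, CC(=O)O
Why: allylic C–H acetoxylation of a terminal alkene through a π-allylpalladium intermediate; acetate attack at the unhindered terminus should give the linear E allylic acetate, the tetrasubstituted enone alkene being inert.

Step 6
Reactants: 8 (2E)-3-[(1S)-1-methoxy-3,4-dimethyl-2-oxocyclohex-3-en-1-yl]prop-2-en-1-yl acetate
Product: 11 3-[(1S,2R)-2-(hydroxymethyl)-4-methoxy-1-methylcyclohex-3-en-1-yl]butan-2-one (both epimers at C3 of the butanone), via dilithium carbinolate 9 (not isolated), via rearranged enolate 10 (not isolated)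
Conditions: MeLi (3.3 equiv), THF, −78 → 0 °C; then KOt-Bu, 18-crown-6, 0 → 40 °C; aq. NH4Cl, 0 °C
Reagents that add atoms: methyllithium, [Li]C
Why: Proposed new method: MeLi cleaves the acetate and adds 1,2 to the enone carbonyl (forming C2–C3); the tertiary 1,5-dien-3-olate 9, once potassium-paired, should undergo an anionic oxy-Cope [3,3] shift in which the alkenyl terminus bonds to the former enone β-carbon (forming C5–C10) while the old ring bond C3–C8 breaks, giving enolate/enol ether 10. The closest known types are the tandem organolithium addition/anionic oxy-Cope rearrangement and the boat-constrained anionic oxy-Cope of 2-vinylbicyclo[2.2.2]oct-5-en-2-olates; its use on a monocyclic 6-alkenyl-6-alkoxycyclohex-2-en-1-olate, where it transposes the ring, is the new element. Ring B is closed by the sigmatropic bond formation itself through a six-membered boat transition state enforced by the C6–C7 bridge between diene positions 1 and 4; no other ring closes here. C5 is set by delivery of the alkenyl group on the ring face it occupies at C8 (self-immolative transfer of the single stereocentre of 8), and C10 by the E geometry, which in the boat array places the CH2O arm cis to C4 on the new ring (the cis-decalin relationship). The step needs 1,2-addition without enolisation (fully substituted β-carbon, small weakly basic nucleophile) and rearrangement rather than fragmentation (methoxy donor on the breaking bond, only one 1,5-diene path). C4 is left uncontrolled on protonation and is set in step 10.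

Step 7
Reactants: 11 3-[(1S,2R)-2-(hydroxymethyl)-4-methoxy-1-methylcyclohex-3-en-1-yl]butan-2-one
Product: 12 [(1R,6S)-3-methoxy-6-methyl-6-(3-oxobutan-2-yl)cyclohex-2-en-1-yl]methyl 4-methylbenzenesulfonate
Conditions: TsCl, Et3N, DMAP (cat.), CH2Cl2, 0 °C
Reagents that add atoms: 4-methylbenzenesulfonyl chloride, Cc1ccc(cc1)S(Cl)(=O)=O
Why: sulfonylation of the primary alcohol under buffered basic conditions, which the acid-labile methyl enol ether should tolerate.

Step 8
Reactants: 12 [(1R,6S)-3-methoxy-6-methyl-6-(3-oxobutan-2-yl)cyclohex-2-en-1-yl]methyl 4-methylbenzenesulfonate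
Product: 14 [(1R,2R,6S)-2-hydroxy-3,3-dimethoxy-6-methyl-6-(3-oxobutan-2-yl)cyclohexyl]methyl 4-methylbenzenesulfonate, via methoxy epoxide 13 (not isolated)
Conditions: mCPBA, NaHCO3, MeOH, −20 °C
Reagents that add atoms: 3-chloroperoxybenzoic acid, OOC(=O)c1cccc(Cl)c1; methanol, CO
Why: epoxidation of the electron-rich enol ether (faster than Baeyer–Villiger oxidation of the ketone) and methanolysis at the acetal carbon give the α-hydroxy dimethyl ketal; attack anti to the CH2OTs group on the neighbouring allylic carbon should give the 9β-alcohol (cis to H-10).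

Step 9
Reactants: 14 [(1R,2R,6S)-2-hydroxy-3,3-dimethoxy-6-methyl-6-(3-oxobutan-2-yl)cyclohexyl]methyl 4-methylbenzenesulfonate
Product: 15 [(1R,2R,6S)-2-[(tert-butyldimethylsilyl)oxy]-3,3-dimethoxy-6-methyl-6-(3-oxobutan-2-yl)cyclohexyl]methyl 4-methylbenzenesulfonate
Conditions: t-BuMe2SiOTf (1.1 equiv), 2,6-lutidine, CH2Cl2, −78 °C
Reagents that add atoms: tert-butyldimethylsilyl trifluoromethanesulfonate, CC(C)(C)[Si](C)(C)OS(=O)(=O)C(F)(F)F
Why: silylation of the hindered secondary alcohol with a silyl triflate at low temperature, where alcohol silylation should outrun enol silylation of the ketone and ketal ionisation.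

Step 10
Reactants: 15 [(1R,2R,6S)-2-[(tert-butyldimethylsilyl)oxy]-3,3-dimethoxy-6-methyl-6-(3-oxobutan-2-yl)cyclohexyl]methyl 4-methylbenzenesulfonate
Product: 16 (1R,4aS,5R,8aS)-5-[(tert-butyldimethylsilyl)oxy]-6,6-dimethoxy-1,8a-dimethyloctahydronaphthalen-2(1H)-one
Conditions: KOt-Bu (3 equiv), t-BuOH/THF, 25 → 50 °C
Reagents that add atoms: none
Why: intramolecular 6-exo-tet C-alkylation of the methyl ketone enolate closes ring A (C1–C2), and the excess alkoxide equilibrates C4; the C8 ketal and the 9β-silyloxy group confine the cis-decalin to the chair–chair form with the C5 methyl axial on ring A (the other form has OTBS/CH3 and OMe/C1 1,3-diaxial contacts), and there only the 4β-epimer has an equatorial C4 methyl.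

Step 11
Reactants: 16 (1R,4aS,5R,8aS)-5-[(tert-butyldimethylsilyl)oxy]-6,6-dimethoxy-1,8a-dimethyloctahydronaphthalen-2(1H)-one
Product: 17 (1R,2R,4aS,5R,8aR)-5-[(tert-butyldimethylsilyl)oxy]-6,6-dimethoxy-1,8a-dimethyldecahydronaphthalen-2-ol
Conditions: Li, NH3(l), THF, EtOH, −78 °C; then NH4Cl
Reagents that add atoms: none
Why: dissolving-metal reduction of the ketone should give the thermodynamically preferred equatorial alcohol, which in the locked conformer is 3α (trans to the C4 methyl); hydride reagents are avoided because the axial C5 methyl blocks axial attack.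

Step 12
Reactants: 18 (2E)-oct-2-enal
Product: 19 (3E)-non-3-en-1-yne
Conditions: Me3SiCHN2, n-BuLi, THF, −78 → 23 °C
Reagents that add atoms: (trimethylsilyl)diazomethane, C[Si](C)(C)C=[N+]=[N-]
Why: Colvin rearrangement: the lithiated silyldiazomethane adds to the aldehyde, Peterson-type elimination gives a diazoalkene, and loss of N2 with 1,2-hydrogen shift gives the terminal alkyne with the E alkene untouched.

Step 13
Reactants: 19 (3E)-non-3-en-1-yne
Product: 21 (1E,3E)-1-iodo-2-methylnona-1,3-diene, via alkenyl(dimethyl)alane 20 (not isolated)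
Conditions: Me3Al (2 equiv), Cp2ZrCl2 (0.25 equiv), CH2Cl2, 0 → 23 °C; then I2, THF, −30 °C
Reagents that add atoms: trimethylaluminium, C[Al](C)C; iodine, II
Why: zirconium-catalysed carboalumination adds CH3 and Al syn across the terminal alkyne (methyl to the internal carbon), and iodinolysis with retention fixes the E trisubstituted alkene.

Step 14
Reactants: 21 (1E,3E)-1-iodo-2-methylnona-1,3-diene; 22 acrylic acid
Product: 23 (2E,4E,6E)-5-methyldodeca-2,4,6-trienoic acid
Conditions: Pd(OAc)2 (5 mol%), K2CO3, n-Bu4NCl, DMF, 40 °C; then 1 M HCl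
Reagents that add atoms: none
Why: Heck coupling under ligand-free phase-transfer conditions; the alkenyl iodide geometry is retained and syn β-hydride elimination gives the 2E alkene.

Step 15
Reactants: 17 (1R,2R,4aS,5R,8aR)-5-[(tert-butyldimethylsilyl)oxy]-6,6-dimethoxy-1,8a-dimethyldecahydronaphthalen-2-ol; 23 (2E,4E,6E)-5-methyldodeca-2,4,6-trienoic acid
Product: 25 (1R,2R,4aS,5R,8aR)-5-[(tert-butyldimethylsilyl)oxy]-6,6-dimethoxy-1,8a-dimethyldecahydronaphthalen-2-yl (2E,4E,6E)-5-methyldodeca-2,4,6-trienoate, via mixed anhydride 24 (not isolated)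
Conditions: 2,4,6-trichlorobenzoyl chloride, Et3N, THF, 23 °C; then 17, DMAP, toluene, 23 °C
Reagents that add atoms: none
Why: Yamaguchi esterification of the equatorial secondary alcohol through the mixed anhydride; no stereocentre is touched.

Step 16
Reactants: 25 (1R,2R,4aS,5R,8aR)-5-[(tert-butyldimethylsilyl)oxy]-6,6-dimethoxy-1,8a-dimethyldecahydronaphthalen-2-yl (2E,4E,6E)-5-methyldodeca-2,4,6-trienoate
Product: 26 (1R,2R,4aS,5R,8aR)-5-[(tert-butyldimethylsilyl)oxy]-1,8a-dimethyl-6-oxodecahydronaphthalen-2-yl (2E,4E,6E)-5-methyldodeca-2,4,6-trienoate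
Conditions: pyridinium p-toluenesulfonate, acetone/H2O (10:1), 50 °C
Reagents that add atoms: water, O
Why: mild acid hydrolysis of the dimethyl ketal should unveil the C8 ketone without loss of the silyl ether or the ester; C9 stays β because the equatorial silyloxy group is also the thermodynamic arrangement.

Step 17
Reactants: 26 (1R,2R,4aS,5R,8aR)-5-[(tert-butyldimethylsilyl)oxy]-1,8a-dimethyl-6-oxodecahydronaphthalen-2-yl (2E,4E,6E)-5-methyldodeca-2,4,6-trienoate
Product: 27 (1R,2R,4aS,5R,8aR)-7-acetyl-5-[(tert-butyldimethylsilyl)oxy]-6-hydroxy-1,8a-dimethyl-1,2,3,4,4a,5,8,8a-octahydronaphthalen-2-yl (2E,4E,6E)-5-methyldodeca-2,4,6-trienoate (enol form of the β-diketone)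
Conditions: MgBr2·OEt2, i-Pr2NEt, 1-acetylbenzotriazole, CH2Cl2, 23 °C
Reagents that add atoms: 1-acetylbenzotriazole, CC(=O)n1nnc2ccccc12
Why: soft-enolisation C-acylation of the ketone at the unhindered C7 methylene (C9 carries the silyloxy group), under conditions mild enough for the trienoate.

Step 18
Reactants: 27 (1R,2R,4aS,5R,8aR)-7-acetyl-5-[(tert-butyldimethylsilyl)oxy]-6-hydroxy-1,8a-dimethyl-1,2,3,4,4a,5,8,8a-octahydronaphthalen-2-yl (2E,4E,6E)-5-methyldodeca-2,4,6-trienoate
Product: 28 (1R,2R,4aS,5R,7Z,8aR)-5-[(tert-butyldimethylsilyl)oxy]-1,8a-dimethyl-6-oxo-7-{1-[(trifluoromethanesulfonyl)oxy]ethylidene}decahydronaphthalen-2-yl (2E,4E,6E)-5-methyldodeca-2,4,6-trienoate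
Conditions: Tf2O, i-Pr2NEt, LiOTf, CH2Cl2, −78 → −20 °C
Reagents that add atoms: trifluoromethanesulfonic anhydride, O=S(=O)(OS(=O)(=O)C(F)(F)F)C(F)(F)F
Why: O-sulfonylation of the lithium-chelated (U-shaped) diketonate at the less hindered acetyl oxygen (the ring oxygen is flanked by the silyloxy group) should give the enol triflate with OTf cis to the ring carbonyl (Z).

Step 19
Reactants: 28 (1R,2R,4aS,5R,7Z,8aR)-5-[(tert-butyldimethylsilyl)oxy]-1,8a-dimethyl-6-oxo-7-{1-[(trifluoromethanesulfonyl)oxy]ethylidene}decahydronaphthalen-2-yl (2E,4E,6E)-5-methyldodeca-2,4,6-trienoate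
Product: 29 (1R,2R,4aS,5R,7Z,8aR)-5-[(tert-butyldimethylsilyl)oxy]-7-(1-hydroxypropan-2-ylidene)-1,8a-dimethyl-6-oxodecahydronaphthalen-2-yl (2E,4E,6E)-5-methyldodeca-2,4,6-trienoate
Conditions: Bu3SnCH2OH, Pd(PPh3)4 (5 mol%), LiCl, 1,4-dioxane, 70 °C
Reagents that add atoms: (tributylstannyl)methanol, OC[Sn](CCCC)(CCCC)CCCC
Why: Stille hydroxymethylation of the activated β-triflyloxy enone with retention of alkene geometry, which puts CH2OH cis to the C8 carbonyl (Z).

Step 20
Reactants: 29 (1R,2R,4aS,5R,7Z,8aR)-5-[(tert-butyldimethylsilyl)oxy]-7-(1-hydroxypropan-2-ylidene)-1,8a-dimethyl-6-oxodecahydronaphthalen-2-yl (2E,4E,6E)-5-methyldodeca-2,4,6-trienoate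
Product: 30 (1R,2R,4aS,5R,7Z,8aR)-5-hydroxy-7-(1-hydroxypropan-2-ylidene)-1,8a-dimethyl-6-oxodecahydronaphthalen-2-yl (2E,4E,6E)-5-methyldodeca-2,4,6-trienoate (CNP0226738.1)
Conditions: HF·pyridine, pyridine, THF, 0 °C
Reagents that add atoms: none
Why: buffered fluoride desilylation of the secondary silyl ether; the buffer is meant to prevent acid-induced cyclodehydration of the Z-γ-hydroxy-enone to a furan.

**Compound list**
1 | 2,3-dimethylcyclohex-2-en-1-one | CC1=C(C)C(=O)CCC1 | starting material
2 | lithium 2,3-dimethylcyclohexa-1,5-dien-1-olate | CC1=C(C)C([O-])=CCC1.[Li+] | intermediate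
3 | 6-hydroxy-2,3-dimethylcyclohex-2-en-1-one (racemic) | CC1=C(C)C(=O)C(O)CC1 | intermediate
4 | 6-methoxy-2,3-dimethylcyclohex-2-en-1-one (racemic) | CC1=C(C)C(=O)C(OC)CC1 | intermediate
5 | potassium 2-methoxy-5,6-dimethylcyclohexa-1,5-dien-1-olate | COC1=C([O-])C(C)=C(C)CC1.[K+] | intermediate
6 | 2-methoxy-5,6-dimethylcyclohexa-1,5-dien-1-yl prop-2-en-1-yl carbonate | COC1=C(OC(=O)OCC=C)C(C)=C(C)CC1 | intermediate
7 | (6S)-6-methoxy-2,3-dimethyl-6-(prop-2-en-1-yl)cyclohex-2-en-1-one | CC1=C(C)C(=O)[C@@](OC)(CC=C)CC1 | intermediate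
8 | (2E)-3-[(1S)-1-methoxy-3,4-dimethyl-2-oxocyclohex-3-en-1-yl]prop-2-en-1-yl acetate | CC1=C(C)C(=O)[C@@](OC)(/C=C/COC(C)=O)CC1 | intermediate
9 | dilithium carbinolate from MeLi addition to 8 (carbinol carbon unassigned) | CC1=C(C)C(C)([O-])[C@@](OC)(/C=C/C[O-])CC1.[Li+].[Li+] | intermediate
10 | enolate/alkoxide after the oxy-Cope shift (enolate geometry unassigned; Li/K counter-ions, drawn as lithium) | COC1=C[C@@H](C[O-])[C@@](C)(C(C)=C(C)[O-])CC1.[Li+].[Li+] | intermediate
11 | 3-[(1S,2R)-2-(hydroxymethyl)-4-methoxy-1-methylcyclohex-3-en-1-yl]butan-2-one (epimers at butanone C3) | COC1=C[C@@H](CO)[C@@](C)(C(C)C(C)=O)CC1 | intermediate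
12 | [(1R,6S)-3-methoxy-6-methyl-6-(3-oxobutan-2-yl)cyclohex-2-en-1-yl]methyl 4-methylbenzenesulfonate | COC1=C[C@@H](COS(=O)(=O)c2ccc(C)cc2)[C@@](C)(C(C)C(C)=O)CC1 | intermediate
13 | β-face methoxy epoxide of 12 | CC(=O)C(C)[C@@]1(C)CC[C@]2(OC)O[C@@H]2[C@H]1COS(=O)(=O)c3ccc(C)cc3 | intermediate
14 | [(1R,2R,6S)-2-hydroxy-3,3-dimethoxy-6-methyl-6-(3-oxobutan-2-yl)cyclohexyl]methyl 4-methylbenzenesulfonate | CC(=O)C(C)[C@@]1(C)CCC(OC)(OC)[C@H](O)[C@H]1COS(=O)(=O)c2ccc(C)cc2 | intermediate
15 | [(1R,2R,6S)-2-[(tert-butyldimethylsilyl)oxy]-3,3-dimethoxy-6-methyl-6-(3-oxobutan-2-yl)cyclohexyl]methyl 4-methylbenzenesulfonate | CC(=O)C(C)[C@@]1(C)CCC(OC)(OC)[C@H](O[Si](C)(C)C(C)(C)C)[C@H]1COS(=O)(=O)c2ccc(C)cc2 | intermediate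
16 | (1R,4aS,5R,8aS)-5-[(tert-butyldimethylsilyl)oxy]-6,6-dimethoxy-1,8a-dimethyloctahydronaphthalen-2(1H)-one | O=C1CC[C@@H]2[C@@H](O[Si](C)(C)C(C)(C)C)C(OC)(OC)CC[C@]2(C)[C@H]1C | intermediate
17 | (1R,2R,4aS,5R,8aR)-5-[(tert-butyldimethylsilyl)oxy]-6,6-dimethoxy-1,8a-dimethyldecahydronaphthalen-2-ol | O[C@@H]1CC[C@@H]2[C@@H](O[Si](C)(C)C(C)(C)C)C(OC)(OC)CC[C@]2(C)[C@H]1C | intermediate
18 | (2E)-oct-2-enal | CCCCC/C=C/C=O | starting material
19 | (3E)-non-3-en-1-yne | CCCCC/C=C/C#C | intermediate
20 | dimethyl[(1E,3E)-2-methylnona-1,3-dien-1-yl]alane | CCCCC/C=C/C(C)=C/[Al](C)C | intermediate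
21 | (1E,3E)-1-iodo-2-methylnona-1,3-diene | CCCCC/C=C/C(C)=C/I | intermediate
22 | acrylic acid | C=CC(=O)O | starting material
23 | (2E,4E,6E)-5-methyldodeca-2,4,6-trienoic acid | CCCCC/C=C/C(C)=C/C=C/C(=O)O | intermediate
24 | (2E,4E,6E)-5-methyldodeca-2,4,6-trienoic 2,4,6-trichlorobenzoic anhydride | CCCCC/C=C/C(C)=C/C=C/C(=O)OC(=O)c1c(Cl)cc(Cl)cc1Cl | intermediate
25 | trienoate of 17 (C8 dimethyl ketal, 9β-OTBS) | CCCCC/C=C/C(C)=C/C=C/C(=O)O[C@@H]1CC[C@@H]2[C@@H](O[Si](C)(C)C(C)(C)C)C(OC)(OC)CC[C@]2(C)[C@H]1C | intermediate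
26 | 8-ketone (9β-OTBS, 3α-trienoate) | CCCCC/C=C/C(C)=C/C=C/C(=O)O[C@@H]1CC[C@@H]2[C@@H](O[Si](C)(C)C(C)(C)C)C(=O)CC[C@]2(C)[C@H]1C | intermediate
27 | 7-acetyl β-diketone, enol form | CCCCC/C=C/C(C)=C/C=C/C(=O)O[C@@H]1CC[C@@H]2[C@@H](O[Si](C)(C)C(C)(C)C)C(O)=C(C(C)=O)C[C@]2(C)[C@H]1C | intermediate
28 | (Z)-enol triflate | CCCCC/C=C/C(C)=C/C=C/C(=O)O[C@@H]1CC[C@@H]2[C@@H](O[Si](C)(C)C(C)(C)C)C(=O)/C(=C(/C)OS(=O)(=O)C(F)(F)F)C[C@]2(C)[C@H]1C | intermediate
29 | 9-O-TBS ether of the target | CCCCC/C=C/C(C)=C/C=C/C(=O)O[C@@H]1CC[C@@H]2[C@@H](O[Si](C)(C)C(C)(C)C)C(=O)/C(=C(/C)CO)C[C@]2(C)[C@H]1C | intermediate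
30 | CNP0226738.1 | CCCCC/C=C/C(C)=C/C=C/C(=O)O[C@@H]1CC[C@@H]2[C@@H](O)C(=O)/C(=C(/C)CO)C[C@]2(C)[C@H]1C | target

**Step count**
Total: 20 steps. Longest linear sequence: 17 steps (steps 1–11 and 15–20); the acid arm is 3 steps (12–14).

**Steps most likely to fail**

1. Step 6. The tertiary alkoxide may cleave ionically without recombination, or the boat [3,3] shift may be too slow under basic conditions so that side reactions of the alkoxide win. Fallback, setting out from 8 and returning at 11: the cascade is given up and the two bonds are made in separate, neutral, known operations. MeLi/CeCl3 (THF, −78 °C, aqueous work-up) should give the tertiary carbinol diol F1. Me3SiCl/imidazole should give the bis(trimethylsilyl) ether F2. Heating F2 (toluene, sealed tube, about 200 °C) should effect the thermal silyloxy-Cope rearrangement to the silyl enol ether F3, with no alkoxide present. K2CO3 in methanol removes both silyl groups and gives 11.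

2. Step 18. Sulfonylation may occur at the ring oxygen, or the enolate geometry may be lost, giving regio- and E/Z-isomeric triflates. Fallback, setting out from 26 and returning at 29: the Z geometry is taken from a furan ring instead. Me3SiOTf/Et3N should give the C7-side trimethylsilyl enol ether F4. A TiCl4-mediated Mukaiyama aldol addition to 1-[(tert-butyldimethylsilyl)oxy]propan-2-one should give the β-hydroxy ketone F5. Camphorsulfonic acid in methanol (primary silyl ether off) and then pyridinium p-toluenesulfonate in warm toluene should cause hemiketalisation and double dehydration to the fused 3-methylfuran F6. Dimethyldioxirane (acetone, −78 °C) should open the furan to the cis-keto-enal F7, and NaBH(OAc)3 should reduce only the aldehyde, giving 29.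

3. Step 10. O-alkylation of the ambident enolate (six-membered cyclic enol ether) or elimination of the tosylate may compete with C-alkylation. Fallback, setting out from 15 and returning at 16: ring A is closed by carbonyl condensation. Kornblum oxidation (DMSO, NaHCO3, 110 °C) should give the keto aldehyde F8. Piperidinium acetate (benzene, 60 °C) should effect intramolecular aldol condensation to the ring-A enone F9. Hydrogenation (H2, Pd/C, EtOAc) followed by NaOMe/MeOH equilibration of C4 should give 16.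

**Further compounds**
F1 | step 6 | (6S)-6-[(1E)-3-hydroxyprop-1-en-1-yl]-6-methoxy-1,2,3-trimethylcyclohex-2-en-1-ol (carbinol carbon unassigned) | CC1=C(C)C(C)(O)[C@@](OC)(/C=C/CO)CC1
F2 | step 6 | bis(trimethylsilyl) ether of F1 | CC1=C(C)C(C)(O[Si](C)(C)C)[C@@](OC)(/C=C/CO[Si](C)(C)C)CC1
F3 | step 6 | trimethylsilyl enol ether/trimethylsilyl ether of 11 (enol ether geometry unassigned) | COC1=C[C@@H](CO[Si](C)(C)C)[C@@](C)(C(C)=C(C)O[Si](C)(C)C)CC1
F4 | step 18 | C7-side trimethylsilyl enol ether of 26 | CCCCC/C=C/C(C)=C/C=C/C(=O)O[C@@H]1CC[C@@H]2[C@@H](O[Si](C)(C)C(C)(C)C)C(O[Si](C)(C)C)=CC[C@]2(C)[C@H]1C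
F5 | step 18 | aldol adduct of F4 with 1-[(tert-butyldimethylsilyl)oxy]propan-2-one (two new centres unassigned) | CCCCC/C=C/C(C)=C/C=C/C(=O)O[C@@H]1CC[C@@H]2[C@@H](O[Si](C)(C)C(C)(C)C)C(=O)C(C(C)(O)CO[Si](C)(C)C(C)(C)C)C[C@]2(C)[C@H]1C
F6 | step 18 | fused 3-methylfuran (9β-OTBS, 3α-trienoate) | CCCCC/C=C/C(C)=C/C=C/C(=O)O[C@@H]1CC[C@@H]2[C@@H](O[Si](C)(C)C(C)(C)C)c3occ(C)c3C[C@]2(C)[C@H]1C
F7 | step 18 | (Z)-keto-enal from furan opening | CCCCC/C=C/C(C)=C/C=C/C(=O)O[C@@H]1CC[C@@H]2[C@@H](O[Si](C)(C)C(C)(C)C)C(=O)/C(=C(/C)C=O)C[C@]2(C)[C@H]1C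
F8 | step 10 | (1S,2R,6S)-2-[(tert-butyldimethylsilyl)oxy]-3,3-dimethoxy-6-methyl-6-(3-oxobutan-2-yl)cyclohexane-1-carbaldehyde | CC(=O)C(C)[C@@]1(C)CCC(OC)(OC)[C@H](O[Si](C)(C)C(C)(C)C)[C@H]1C=O
F9 | step 10 | ring-A enone (C1=C2, 3-one; C4 unassigned) | O=C1C=C[C@@H]2[C@@H](O[Si](C)(C)C(C)(C)C)C(OC)(OC)CC[C@]2(C)C1C
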